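The 3-bromooxane is traced back to a 2,2,5-trisubstituted oxolane holding the same oxygen: O1, C6 (CH3, vinyl), C5, C4 and C3 (CHBr) of the oxane form a five-atom unit that can exist as an oxolane before C2 is inserted between O1 and C3 by bromide-induced ring expansion through a bicyclic oxonium ion. The key step builds this oxolane in one flask: an epoxide-bearing Grignard reagent adds to an α-benzyloxy aldehyde (C3–C4 bond) and the resulting alkoxide oxygen opens the epoxide (O1–C6 bond), setting both ring stereocentres. The precursors are an acyclic epoxy iodide and O-benzyl lactaldehyde; the oxabicycle comes from 2,5-dimethylfuran by cycloaddition.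

Key step: step 5

Assumption: in step 1 the oxazaborolidinium ion is taken as the enantiomer that shields the Re face at C-2 of the coordinated enal.

Step 1
Reactants: 1 2,5-dimethylfuran; 2 (E)-but-2-enal
Product: 4 (1R,2R,3R,4S)-1,3,4-trimethyl-7-oxabicyclo[2.2.1]heptane-2-carbaldehyde, via oxanorbornene adduct 3 (not isolated)
Conditions: 3,3-diphenyl-1-(o-tolyl)tetrahydro-1H,3H-pyrrolo[1,2-c][1,3,2]oxazaborole·HN(SO2CF3)2 (20 mol %, enantiomer giving the (1R,2R,3R,4S)-adduct), CH2Cl2, −78 °C; Et3N; then H2 (1 atm), Pd/C, EtOAc, −20 → 0 °C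
Reagents that add atoms: none
Why: Lewis-acid-catalysed Diels–Alder reaction that dearomatises the cheap furan should give the kinetic endo adduct (formyl endo, methyl exo) with the diene bonding to the Si face at C-2 of the enal under control of the chiral oxazaborolidinium ion, which sets all four stereocentres at once, and immediate hydrogenation of the strained alkene blocks cycloreversion without creating a stereocentre.

Step 2
Reactants: 5 but-2-yne; 6 oxirane
Product: 9 (E)-3-methylpent-3-en-1-ol, via alkenylalane 7 (not isolated), via lithium alanate 8 (not isolated)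
Conditions: i-Bu2AlH, heptane, 50 °C; MeLi, Et2O, 0 °C; oxirane, THF, −30 °C → rt; aqueous work-up
Reagents that add atoms: none
Why: cis-Hydroalumination of the symmetrical alkyne followed by opening of oxirane by the alkenyl alanate with retention of the alkene geometry should give only the (E)-trisubstituted homoallylic alcohol.

Step 3
Reactants: 9 (E)-3-methylpent-3-en-1-ol
Product: 10 2-[(2R,3R)-2,3-dimethyloxiran-2-yl]ethan-1-ol
Conditions: 1,2:4,5-di-O-isopropylidene-β-D-erythro-hexo-2,3-diulo-2,6-pyranose (D-fructose-derived ketone, 30 mol %), Oxone (2KHSO5·KHSO4·K2SO4), K2CO3, n-Bu4NHSO4, MeCN–CH2(OMe)2–aq. Na2B4O7 buffer, 0 °C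
Reagents that add atoms: potassium peroxymonosulfate (KHSO5), [K+].[O-]S(=O)(=O)OO
Why: Shi asymmetric epoxidation, in which the chiral dioxirane transfers oxygen through a spiro transition state to one face of the trans-trisubstituted alkene, should give the (2R,3R)-epoxide whose quaternary carbon later becomes the methyl-bearing ring carbon next to oxygen.

Step 4
Reactants: 10 2-[(2R,3R)-2,3-dimethyloxiran-2-yl]ethan-1-ol
Product: 11 (2R,3R)-2-(2-iodoethyl)-2,3-dimethyloxirane
Conditions: I2, PPh3, imidazole, CH2Cl2, 0 °C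
Reagents that add atoms: iodine, [I][I]
Why: Appel-type iodination of the primary alcohol under imidazole-buffered conditions should leave the trisubstituted epoxide and its two stereocentres untouched.

Step 5
Reactants: 11 (2R,3R)-2-(2-iodoethyl)-2,3-dimethyloxirane; 12 (S)-2-(benzyloxy)propanal
Product: 16 (1R)-1-[(2S,5S)-5-[(1S)-1-(benzyloxy)ethyl]-2-methyloxolan-2-yl]ethan-1-ol, via alkyllithium 13 (not isolated), via Grignard reagent 14 (not isolated), via hydroxy epoxide 15 (not isolated)
Conditions: t-BuLi (2 equiv), Et2O–pentane, −78 °C; MgBr2·OEt2; then 12 premixed with MgBr2·OEt2, CH2Cl2, −78 °C; then (±)-camphor-10-sulfonic acid, −78 → 0 °C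
Reagents that add atoms: none
Why: Iodine–lithium exchange and transmetalation give the Grignard reagent 14, which adds to the aldehyde held in a five-membered magnesium chelate with the benzyloxy group (Cram-chelate addition, as known for O-benzyl lactaldehyde) and so forms the CH2–CH(O) bond; on acidification the new hydroxyl of 15 attacks the protonated epoxide at its quaternary carbon and forms the O–C(CH3) bond (acid-catalysed cyclisation of a γ,δ-epoxy alcohol, as in the formation of furanoid linalool oxides). The oxolane is closed in the 5-exo-tet mode with inversion at the attacked carbon. The new CH–O stereocentre (S) is controlled by the benzyloxy-bearing stereocentre through the chelate, the nucleophile entering from the side of its hydrogen to give the syn adduct; the quaternary O–C(CH3) stereocentre (S) is controlled by the (R)-epoxide carbon from step 3 because the opening is stereospecific. The step needs syn over anti addition, secured by the chelating benzyl ether and MgBr2, and attack at the tertiary instead of the secondary epoxide carbon, secured by the exo mode (five- against six-membered ring) and the higher cation-stabilising ability of the tertiary carbon under acid. Low temperature and magnesium as counter-ion should keep the carbanion from attacking its own epoxide.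

Step 6
Reactants: 16 (1R)-1-[(2S,5S)-5-[(1S)-1-(benzyloxy)ethyl]-2-methyloxolan-2-yl]ethan-1-ol
Product: 17 tert-butyl{(1R)-1-[(2S,5S)-5-[(1S)-1-(benzyloxy)ethyl]-2-methyloxolan-2-yl]ethoxy}dimethylsilane
Conditions: TBSOTf, 2,6-lutidine, CH2Cl2, −78 → 0 °C
Reagents that add atoms: tert-butyldimethylsilyl trifluoromethanesulfonate, CC(C)(C)[Si](C)(C)OS(=O)(=O)C(F)(F)F
Why: Silylation of the hindered secondary hydroxyl with the silyl triflate masks the future vinyl group as a 1-silyloxyethyl unit that withstands the later oxidation, enolate, Grignard and oxonium chemistry.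

Step 7
Reactants: 17 tert-butyl{(1R)-1-[(2S,5S)-5-[(1S)-1-(benzyloxy)ethyl]-2-methyloxolan-2-yl]ethoxy}dimethylsilane
Product: 18 (1S)-1-[(2S,5S)-5-[(1R)-1-{[tert-butyl(dimethyl)silyl]oxy}ethyl]-5-methyloxolan-2-yl]ethan-1-ol
Conditions: H2 (1 atm), Pd(OH)2/C, EtOAc, rt
Reagents that add atoms: none
Why: Hydrogenolysis of the benzyl ether should free the auxiliary carbinol without touching the silyl ether or the oxolane.

Step 8
Reactants: 18 (1S)-1-[(2S,5S)-5-[(1R)-1-{[tert-butyl(dimethyl)silyl]oxy}ethyl]-5-methyloxolan-2-yl]ethan-1-ol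
Product: 19 1-[(2S,5S)-5-[(1R)-1-{[tert-butyl(dimethyl)silyl]oxy}ethyl]-5-methyloxolan-2-yl]ethan-1-one
Conditions: Dess–Martin periodinane (1,1,1-triacetoxy-1,1-dihydro-1,2-benziodoxol-3(1H)-one), NaHCO3, CH2Cl2, 0 °C → rt
Reagents that add atoms: none
Why: Dess–Martin oxidation under buffered, non-epimerising conditions should give the methyl ketone and removes the auxiliary stereocentre whose only task was to control the adjacent ring carbon.

Step 9
Reactants: 19 1-[(2S,5S)-5-[(1R)-1-{[tert-butyl(dimethyl)silyl]oxy}ethyl]-5-methyloxolan-2-yl]ethan-1-one; 4 (1R,2R,3R,4S)-1,3,4-trimethyl-7-oxabicyclo[2.2.1]heptane-2-carbaldehyde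
Product: 22 (E)-1-[(2S,5S)-5-[(1R)-1-{[tert-butyl(dimethyl)silyl]oxy}ethyl]-5-methyloxolan-2-yl]-3-[(1R,2R,3R,4S)-1,3,4-trimethyl-7-oxabicyclo[2.2.1]heptan-2-yl]prop-2-en-1-one, via aldol adduct 20 (not isolated), via mesylate 21 (not isolated)
Conditions: LiN(i-Pr)2, THF, −78 °C; 4; then MsCl, Et3N, −78 °C → rt
Reagents that add atoms: none
Why: Directed aldol addition of the kinetic methyl-side lithium enolate to the aldehyde followed by mesylation and E1cB elimination (aldol condensation) should join the two fragments as the (E)-enone without disturbing the α-alkoxy stereocentre.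

Step 10
Reactants: 22 the (E)-enone of step 9
Product: 23 1-[(2S,5S)-5-[(1R)-1-{[tert-butyl(dimethyl)silyl]oxy}ethyl]-5-methyloxolan-2-yl]-3-[(1R,2R,3R,4S)-1,3,4-trimethyl-7-oxabicyclo[2.2.1]heptan-2-yl]propan-1-one
Conditions: H2 (1 atm), Pd/C, EtOAc, rt
Reagents that add atoms: none
Why: Heterogeneous hydrogenation should saturate only the conjugated C=C bond, and no stereocentre is formed.

Step 11
Reactants: 23 the saturated ketone of step 10
Product: 24 (2R)-2-[(2S,5S)-5-[(1R)-1-{[tert-butyl(dimethyl)silyl]oxy}ethyl]-5-methyloxolan-2-yl]-4-[(1R,2R,3R,4S)-1,3,4-trimethyl-7-oxabicyclo[2.2.1]heptan-2-yl]butan-2-ol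
Conditions: MeMgBr, Et2O–CH2Cl2, −78 °C
Reagents that add atoms: methylmagnesium bromide, C[Mg]Br
Why: Cram-chelate-controlled Grignard addition, in which magnesium bridges the ketone oxygen and the oxolane oxygen and the methyl group adds from the side of the ring C–H, should set the tertiary carbinol as (R).

Step 12
Reactants: 24 the tertiary alcohol of step 11
Product: 26 tert-butyl{(1R)-1-[(2S,5R,6S)-5-bromo-2,6-dimethyl-6-{2-[(1R,2R,3R,4S)-1,3,4-trimethyl-7-oxabicyclo[2.2.1]heptan-2-yl]ethyl}oxan-2-yl]ethoxy}dimethylsilane, via oxonium triflate 25 (not isolated)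
Conditions: Tf2O, 2,6-di-tert-butyl-4-methylpyridine, CH2Cl2, −78 °C; then n-Bu4NBr, −78 → 0 °C
Reagents that add atoms: tetrabutylammonium bromide, [Br-].CCCC[N+](CCCC)(CCCC)CCCC
Why: Proposed new method: triflation of the tertiary hydroxyl lets the antiperiplanar oxolane oxygen displace it from the rear (inversion at the quaternary carbon) to give the bicyclic epoxonium ion 25, which bromide should open at the secondary carbon with inversion, while opening at the quaternary carbon only gives a tertiary bromide that can re-ionise through the same ion, so that the ether with oxygen on the more substituted carbon accumulates as the (2S,3R)-3-bromooxane; the closest known reaction types are the stereospecific zinc acetate-mediated rearrangement–ring expansion of tetrahydrofuranyl carbinyl sulfonates to oxan-3-yl acetates and the kinetic-to-thermodynamic oxolane-to-oxane isomerisation of haloetherification products.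

Step 13
Reactants: 26 the bromooxane silyl ether of step 12
Product: 27 (1R)-1-[(2S,5R,6S)-5-bromo-2,6-dimethyl-6-{2-[(1R,2R,3R,4S)-1,3,4-trimethyl-7-oxabicyclo[2.2.1]heptan-2-yl]ethyl}oxan-2-yl]ethan-1-ol
Conditions: HF·pyridine, THF, 0 °C → rt
Reagents that add atoms: none
Why: Fluoride-mediated cleavage of the silyl ether should leave the hindered secondary bromide and both cyclic ethers intact.

Step 14
Reactants: 27 the bromooxane alcohol of step 13
Product: 28 (2S,3R,6S)-3-bromo-6-ethenyl-2,6-dimethyl-2-{2-[(1R,2R,3R,4S)-1,3,4-trimethyl-7-oxabicyclo[2.2.1]heptan-2-yl]ethyl}oxane (dactylopyranoid)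
Conditions: methyl N-(triethylammoniosulfonyl)carbamate (Burgess reagent), PhMe, 70 °C
Reagents that add atoms: none
Why: Burgess dehydration (syn elimination of the sulfamate ester) can only remove a hydrogen of the methyl group because the other neighbour is quaternary, so the vinyl group should form regiospecifically and no stereocentre is touched.

Compound list

1 | 2,5-dimethylfuran | Cc1ccc(C)o1 | starting material
2 | (E)-but-2-enal | C/C=C/C=O | starting material
3 | (1R,2R,3R,4S)-1,3,4-trimethyl-7-oxabicyclo[2.2.1]hept-5-ene-2-carbaldehyde (endo-formyl, exo-methyl) | O=C[C@@H]1[C@@H](C)[C@]2(C)C=C[C@@]1(C)O2 | intermediate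
4 | (1R,2R,3R,4S)-1,3,4-trimethyl-7-oxabicyclo[2.2.1]heptane-2-carbaldehyde | O=C[C@@H]1[C@@H](C)[C@]2(C)CC[C@@]1(C)O2 | intermediate
5 | but-2-yne | CC#CC | starting material
6 | oxirane | C1CO1 | starting material
7 | (E)-but-2-en-2-yl(diisobutyl)alane (H and Al cis) | C/C=C(C)/[Al](CC(C)C)CC(C)C | intermediate
8 | lithium (E)-but-2-en-2-yl(diisobutyl)(methyl)alanate | [Li+].C/C=C(C)/[Al-](C)(CC(C)C)CC(C)C | intermediate
9 | (E)-3-methylpent-3-en-1-ol | C/C=C(C)/CCO | intermediate
10 | 2-[(2R,3R)-2,3-dimethyloxiran-2-yl]ethan-1-ol | C[C@H]1O[C@]1(C)CCO | intermediate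
11 | (2R,3R)-2-(2-iodoethyl)-2,3-dimethyloxirane | C[C@H]1O[C@]1(C)CCI | intermediate
12 | (S)-2-(benzyloxy)propanal | C[C@H](OCc1ccccc1)C=O | starting material
13 | {2-[(2R,3R)-2,3-dimethyloxiran-2-yl]ethyl}lithium | C[C@H]1O[C@]1(C)CC[Li] | intermediate
14 | {2-[(2R,3R)-2,3-dimethyloxiran-2-yl]ethyl}magnesium bromide | C[C@H]1O[C@]1(C)CC[Mg]Br | intermediate
15 | (2S,3S)-2-(benzyloxy)-5-[(2R,3R)-2,3-dimethyloxiran-2-yl]pentan-3-ol | C[C@H]1O[C@]1(C)CC[C@H](O)[C@H](C)OCc1ccccc1 | intermediate
16 | (1R)-1-[(2S,5S)-5-[(1S)-1-(benzyloxy)ethyl]-2-methyloxolan-2-yl]ethan-1-ol | C[C@H](OCc1ccccc1)[C@@H]1CC[C@](C)(O1)[C@@H](C)O | intermediate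
17 | tert-butyl{(1R)-1-[(2S,5S)-5-[(1S)-1-(benzyloxy)ethyl]-2-methyloxolan-2-yl]ethoxy}dimethylsilane | C[C@H](OCc1ccccc1)[C@@H]1CC[C@](C)(O1)[C@@H](C)O[Si](C)(C)C(C)(C)C | intermediate
18 | (1S)-1-[(2S,5S)-5-[(1R)-1-{[tert-butyl(dimethyl)silyl]oxy}ethyl]-5-methyloxolan-2-yl]ethan-1-ol | C[C@H](O)[C@@H]1CC[C@](C)(O1)[C@@H](C)O[Si](C)(C)C(C)(C)C | intermediate
19 | 1-[(2S,5S)-5-[(1R)-1-{[tert-butyl(dimethyl)silyl]oxy}ethyl]-5-methyloxolan-2-yl]ethan-1-one | CC(=O)[C@@H]1CC[C@](C)(O1)[C@@H](C)O[Si](C)(C)C(C)(C)C | intermediate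
20 | β-hydroxy ketone from 19 and 4 (aldol adduct, both epimers at the new carbinol carbon) | O=C(CC(O)[C@@H]1[C@@H](C)[C@]2(C)CC[C@@]1(C)O2)[C@@H]1CC[C@](C)(O1)[C@@H](C)O[Si](C)(C)C(C)(C)C | intermediate
21 | methanesulfonate of 20 | O=C(CC(OS(C)(=O)=O)[C@@H]1[C@@H](C)[C@]2(C)CC[C@@]1(C)O2)[C@@H]1CC[C@](C)(O1)[C@@H](C)O[Si](C)(C)C(C)(C)C | intermediate
22 | (E)-1-[(2S,5S)-5-[(1R)-1-{[tert-butyl(dimethyl)silyl]oxy}ethyl]-5-methyloxolan-2-yl]-3-[(1R,2R,3R,4S)-1,3,4-trimethyl-7-oxabicyclo[2.2.1]heptan-2-yl]prop-2-en-1-one | O=C(/C=C/[C@@H]1[C@@H](C)[C@]2(C)CC[C@@]1(C)O2)[C@@H]1CC[C@](C)(O1)[C@@H](C)O[Si](C)(C)C(C)(C)C | intermediate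
23 | 1-[(2S,5S)-5-[(1R)-1-{[tert-butyl(dimethyl)silyl]oxy}ethyl]-5-methyloxolan-2-yl]-3-[(1R,2R,3R,4S)-1,3,4-trimethyl-7-oxabicyclo[2.2.1]heptan-2-yl]propan-1-one | O=C(CC[C@@H]1[C@@H](C)[C@]2(C)CC[C@@]1(C)O2)[C@@H]1CC[C@](C)(O1)[C@@H](C)O[Si](C)(C)C(C)(C)C | intermediate
24 | (2R)-2-[(2S,5S)-5-[(1R)-1-{[tert-butyl(dimethyl)silyl]oxy}ethyl]-5-methyloxolan-2-yl]-4-[(1R,2R,3R,4S)-1,3,4-trimethyl-7-oxabicyclo[2.2.1]heptan-2-yl]butan-2-ol | C[C@@](O)(CC[C@@H]1[C@@H](C)[C@]2(C)CC[C@@]1(C)O2)[C@@H]1CC[C@](C)(O1)[C@@H](C)O[Si](C)(C)C(C)(C)C | intermediate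
25 | bicyclic epoxonium triflate (oxolane oxygen bonded also to the former carbinol carbon, inverted there) | C[C@@H](O[Si](C)(C)C(C)(C)C)[C@]1(C)CC[C@@H]2[O+]1[C@@]2(C)CC[C@@H]1[C@@H](C)[C@]2(C)CC[C@@]1(C)O2.[O-]S(=O)(=O)C(F)(F)F | intermediate
26 | tert-butyl{(1R)-1-[(2S,5R,6S)-5-bromo-2,6-dimethyl-6-{2-[(1R,2R,3R,4S)-1,3,4-trimethyl-7-oxabicyclo[2.2.1]heptan-2-yl]ethyl}oxan-2-yl]ethoxy}dimethylsilane | C[C@@H](O[Si](C)(C)C(C)(C)C)[C@]1(C)CC[C@@H](Br)[C@](C)(CC[C@@H]2[C@@H](C)[C@]3(C)CC[C@@]2(C)O3)O1 | intermediate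
27 | (1R)-1-[(2S,5R,6S)-5-bromo-2,6-dimethyl-6-{2-[(1R,2R,3R,4S)-1,3,4-trimethyl-7-oxabicyclo[2.2.1]heptan-2-yl]ethyl}oxan-2-yl]ethan-1-ol | C[C@@H](O)[C@]1(C)CC[C@@H](Br)[C@](C)(CC[C@@H]2[C@@H](C)[C@]3(C)CC[C@@]2(C)O3)O1 | intermediate
28 | (2S,3R,6S)-3-bromo-6-ethenyl-2,6-dimethyl-2-{2-[(1R,2R,3R,4S)-1,3,4-trimethyl-7-oxabicyclo[2.2.1]heptan-2-yl]ethyl}oxane (dactylopyranoid) | C=C[C@]1(C)CC[C@@H](Br)[C@](C)(CC[C@@H]2[C@@H](C)[C@]3(C)CC[C@@]2(C)O3)O1 | target

Total step count: 14. Longest linear sequence: 13 steps (steps 2 to 14, from but-2-yne); step 1 supplies the second fragment.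

Steps most likely to fail

Step 12, which bears the label "Proposed new method:". The oxonium ion may be captured by bromide at the quaternary carbon without later isomerisation. The tertiary centre may also ionise without assistance from the ring oxygen, which would open the way to a 1,2-hydride shift towards an oxocarbenium ion, to proton loss, and to erosion of configuration at the quaternary carbon. The fallback uses known reaction types only, sets out from 24 and comes back at 26. Me3SiBr in CH2Cl2 converts 24 into the ring-retained tertiary bromide tert-butyl{(1R)-1-[(2S,5S)-5-{(2R)-2-bromo-4-[(1R,2R,3R,4S)-1,3,4-trimethyl-7-oxabicyclo[2.2.1]heptan-2-yl]butan-2-yl}-2-methyloxolan-2-yl]ethoxy}dimethylsilane F1, whose configuration at the bromine-bearing carbon is of no consequence. Zinc dust in EtOH–AcOH opens this β-bromo ether reductively (Boord elimination) to the hydroxy alkene (2R,3S,6E)-2-{[tert-butyl(dimethyl)silyl]oxy}-3,7-dimethyl-9-[(1R,2R,3R,4S)-1,3,4-trimethyl-7-oxabicyclo[2.2.1]heptan-2-yl]non-6-en-3-ol F2; the elimination is not expected to be stereospecific, so the (E)-isomer would have to be separated from the (Z)-isomer. N-Bromosuccinimide in (CF3)2CHOH then closes the oxane by 6-endo bromoetherification (Markovnikov, anti addition). In the chair-like transition state the bulky 1-silyloxyethyl group should take the equatorial position, which is expected to favour 26.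

Step 5, the key step. The carbanion may attack its own epoxide during halogen–lithium exchange, and chelation control may be incomplete. The fallback sets out from 11 and comes back at 16. Zinc dust with LiCl in THF inserts into the C–I bond to give the non-basic reagent {2-[(2R,3R)-2,3-dimethyloxiran-2-yl]ethyl}zinc iodide F3, which tolerates the epoxide. It is added to 12 in the presence of MgBr2·OEt2, which both activates the aldehyde and holds the chelate, so that 15 forms as before, and the same treatment with camphor-10-sulfonic acid closes the oxolane. Both bonds are still formed in one flask.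

Step 1. The acid-sensitive furan may decompose under the strong Lewis acid, the adduct may revert before hydrogenation, and endo or facial selectivity may be insufficient. The fallback sets out from 1 and comes back at 4. Cycloaddition of 1 with 3-[(E)-but-2-enoyl]-1,3-oxazolidin-2-one is run under the divalent copper catalyst [Cu((R,R)-t-Bu-box)](SbF6)2 (box = 2,2′-(propane-2,2-diyl)bis(4-tert-butyl-4,5-dihydro-1,3-oxazole)), a bidentate dienophile–catalyst pair known for furan cycloadditions, to give the endo imide 3-{[(1R,2R,3R,4S)-1,3,4-trimethyl-7-oxabicyclo[2.2.1]hept-5-en-2-yl]carbonyl}-1,3-oxazolidin-2-one F4. Hydrogenation (H2, Pd/C) gives 3-{[(1R,2R,3R,4S)-1,3,4-trimethyl-7-oxabicyclo[2.2.1]heptan-2-yl]carbonyl}-1,3-oxazolidin-2-one F5. LiBH4 in THF–MeOH removes the oxazolidinone to give [(1R,2S,3R,4S)-1,3,4-trimethyl-7-oxabicyclo[2.2.1]heptan-2-yl]methanol F6, and Dess–Martin oxidation returns 4.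

Further compounds

F1 | step 12 | tert-butyl{(1R)-1-[(2S,5S)-5-{(2R)-2-bromo-4-[(1R,2R,3R,4S)-1,3,4-trimethyl-7-oxabicyclo[2.2.1]heptan-2-yl]butan-2-yl}-2-methyloxolan-2-yl]ethoxy}dimethylsilane | C[C@@](Br)(CC[C@@H]1[C@@H](C)[C@]2(C)CC[C@@]1(C)O2)[C@@H]1CC[C@](C)(O1)[C@@H](C)O[Si](C)(C)C(C)(C)C
F2 | step 12 | (2R,3S,6E)-2-{[tert-butyl(dimethyl)silyl]oxy}-3,7-dimethyl-9-[(1R,2R,3R,4S)-1,3,4-trimethyl-7-oxabicyclo[2.2.1]heptan-2-yl]non-6-en-3-ol | C[C@@H](O[Si](C)(C)C(C)(C)C)[C@@](C)(O)CC/C=C(\C)CC[C@@H]1[C@@H](C)[C@]2(C)CC[C@@]1(C)O2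
F3 | step 5 | {2-[(2R,3R)-2,3-dimethyloxiran-2-yl]ethyl}zinc iodide | C[C@H]1O[C@]1(C)CC[Zn]I
F4 | step 1 | 3-{[(1R,2R,3R,4S)-1,3,4-trimethyl-7-oxabicyclo[2.2.1]hept-5-en-2-yl]carbonyl}-1,3-oxazolidin-2-one | O=C([C@@H]1[C@@H](C)[C@]2(C)C=C[C@@]1(C)O2)N1CCOC1=O
F5 | step 1 | 3-{[(1R,2R,3R,4S)-1,3,4-trimethyl-7-oxabicyclo[2.2.1]heptan-2-yl]carbonyl}-1,3-oxazolidin-2-one | O=C([C@@H]1[C@@H](C)[C@]2(C)CC[C@@]1(C)O2)N1CCOC1=O
F6 | step 1 | [(1R,2S,3R,4S)-1,3,4-trimethyl-7-oxabicyclo[2.2.1]heptan-2-yl]methanol | OC[C@@H]1[C@@H](C)[C@]2(C)CC[C@@]1(C)O2
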